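Numbering the decalin as a naphthalene (C1 side chain, C3 OAc, C4 CH3, C7 =CH2), ring B (C1–C4, C4a, C8a) is disconnected at C1–C8a and C4–C4a. One catalyst-controlled endo Diels–Alder reaction between cyclohex-2-enone (ring A; C8a=C4a) and an enantiopure acyclic (E,Z)-2-siloxy-1,3-diene that already carries the side-chain stereodiad forms both bonds, ring B, and the C1 and C4a stereocentres. It exploits the C3 oxygen of ring B, which marks C1–C4 as a latent siloxydiene, and the ring A C8 position, where the enone carbonyl lands and is later converted into the C7=CH2/C8=C8a diene. C4 and C3 are then set by equilibration and reduction.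

Key step: step 5

Assumption (step 1): the (R)-configured phosphoric acid is taken to direct the crotylboronate to the Re face of the glyoxylate aldehyde, as with other aldehydes; if the sense were opposite, the (S)-acid would be used.
Assumption (step 5): the (R)-configured oxazaborolidinium ion is taken to bind cyclohex-2-enone like other s-trans α,β-unsaturated carbonyl compounds (α-C–H···O contact) and to leave its Cα Re face open; if the sense were opposite, the (S)-catalyst would be used.

Step 1
Reactants: 1 ethyl glyoxylate, 2 (Z)-crotylboronic acid pinacol ester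
Product: 4 ethyl (2R,3S)-2-hydroxy-3-methylpent-4-enoate, via pinacol borate ester 3 (not isolated)
Conditions: (R)-3,3'-bis(2,4,6-triisopropylphenyl)-1,1'-binaphthyl-2,2'-diyl hydrogen phosphate (5 mol%), 4 Å molecular sieves, toluene, −40 °C; aqueous work-up
Reagents that add atoms: none
Why: Catalytic asymmetric crotylboration through a closed chair (Zimmerman–Traxler) transition state should translate the Z geometry of 2 into the syn (2R,3S) relationship, while the chiral phosphoric acid, hydrogen-bonded to a boronate oxygen and the formyl C–H, directs attack to the aldehyde Re face.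

Step 2
Reactants: 4 ethyl (2R,3S)-2-hydroxy-3-methylpent-4-enoate
Product: 5 (2R,3S)-2-hydroxy-N-methoxy-N,3-dimethylpent-4-enamide
Conditions: MeNH(OMe)·HCl, i-PrMgCl, THF, −20 to 0 °C
Reagents that add atoms: N,O-dimethylhydroxylamine hydrochloride, CNOC.Cl
Why: Weinreb amide formation by aminolysis of the ester with the magnesium amide made in the flask should proceed without touching C2, which is carried as its magnesium alkoxide; no new stereocentre arises.

Step 3
Reactants: 5 (2R,3S)-2-hydroxy-N-methoxy-N,3-dimethylpent-4-enamide, 6 pent-1-en-3-one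
Product: 7 (2R,3S,4E)-2-hydroxy-N-methoxy-N,3-dimethyl-6-oxooct-4-enamide
Conditions: second-generation Hoveyda–Grubbs catalyst [RuCl2(H2IMes)(=CH-C6H4-2-O-i-Pr)] (5 mol%), excess 6, CH2Cl2, 40 °C
Reagents that add atoms: none
Why: Olefin cross-metathesis of a terminal alkene with an electron-poor vinyl ketone is selective for the cross product and should give the E enone under thermodynamic control, leaving the allylic stereocentre untouched.

Step 4
Reactants: 7 (2R,3S,4E)-2-hydroxy-N-methoxy-N,3-dimethyl-6-oxooct-4-enamide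
Product: 8 (2R,3S,4E,6Z)-N-methoxy-N,3-dimethyl-2,6-bis(triisopropylsilyloxy)octa-4,6-dienamide
Conditions: i-Pr3SiOSO2CF3 (2.5 equiv), Et3N, CH2Cl2, −78 to 0 °C
Reagents that add atoms: triisopropylsilyl trifluoromethanesulfonate, CC(C)[Si](C(C)C)(C(C)C)OS(=O)(=O)C(F)(F)F
Why: Soft enolisation (silyl triflate/amine) of the ethyl enone at its α′-CH2 should give the 2-siloxydiene, preferentially as the Z enol ether, while the same reagent silylates the C2 hydroxyl; the enol ether geometry only decides the transient C4 configuration corrected in step 9.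

Step 5
Reactants: 8 (2R,3S,4E,6Z)-N-methoxy-N,3-dimethyl-2,6-bis(triisopropylsilyloxy)octa-4,6-dienamide, 9 cyclohex-2-en-1-one
Product: 10 (2R,3S)-N-methoxy-N-methyl-3-[(1R,4R,4aS,8aS)-4-methyl-8-oxo-3-(triisopropylsilyloxy)-1,4,4a,5,6,7,8,8a-octahydronaphthalen-1-yl]-2-(triisopropylsilyloxy)butanamide
Conditions: (R)-1-(2-methylphenyl)-3,3-diphenyltetrahydro-1H,3H-pyrrolo[1,2-c][1,3,2]oxazaborole (20 mol%), HN(SO2CF3)2 (17 mol%), CH2Cl2, −78 to −20 °C
Reagents that add atoms: none
Why: The N-protonated oxazaborolidine binds the carbonyl of 9 and lowers its LUMO for a concerted, asynchronous normal-demand [4+2] cycloaddition in which the siloxy-activated C4 terminus of the diene bonds first to the enone β-carbon (C4a) and C1 then closes onto the α-carbon (C8a); the closest known reaction type is the oxazaborolidinium-catalysed Diels–Alder reaction of cyclic enones with 2-siloxy-1,3-dienes. Ring B is closed by this intermolecular [4+2] annulation onto the cis double bond of the preformed ring A, suprafacially on both partners, so the ring fusion is cis. C4a and C8a are set by the catalyst, which shields one enone face and leaves the Cα Re face open; C1 follows from the endo rule (carbonyl under the diene) together with the 4E geometry, which places the side chain cis to ring A; C4 follows from the 6Z enol ether geometry and is corrected in step 9, and C8a is erased in step 7. The step needs regioselectivity, secured by the C3 siloxy group (nucleophilic C4 terminus to the β-carbon) and the C1 alkyl group, endo selectivity, secured by the Lewis-acid-bound carbonyl, and π-facial selectivity on the diene relative to its existing allylic stereocentre. Because that centre (H, CH3, CH(OSi)C(O)N) biases the diene only weakly, the facial outcome is placed under catalyst control: once the enone face and the endo orientation are fixed, only one diene face can be presented.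

Step 6
Reactants: 10 (2R,3S)-N-methoxy-N-methyl-3-[(1R,4R,4aS,8aS)-4-methyl-8-oxo-3-(triisopropylsilyloxy)-1,4,4a,5,6,7,8,8a-octahydronaphthalen-1-yl]-2-(triisopropylsilyloxy)butanamide
Product: 13 (2R,3S)-N-methoxy-N-methyl-3-[(1R,4R,4aS,8aS)-4-methyl-7-methylidene-8-oxo-3-(triisopropylsilyloxy)-1,4,4a,5,6,7,8,8a-octahydronaphthalen-1-yl]-2-(triisopropylsilyloxy)butanamide, via Mannich base 11 (not isolated), via trimethylammonium iodide 12 (not isolated)
Conditions: LiN(i-Pr)2 (1.1 equiv), THF, −78 °C; CH2=NMe2+ I−, −78 to 0 °C; MeI, rt; aqueous NaHCO3, CH2Cl2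
Reagents that add atoms: N,N-dimethylmethyleneiminium iodide (Eschenmoser's salt), C=[N+](C)C.[I-]
Why: Kinetic deprotonation at the less hindered C7 methylene (not the C8a methine), Mannich reaction of the lithium enolate with the iminium salt and quaternisation/E1cB loss of trimethylamine should give the α-methylene ketone (Eschenmoser methylenation); the transient C7 centre is lost on elimination and the hindered silyl enol ether should not compete at low temperature.

Step 7
Reactants: 13 (2R,3S)-N-methoxy-N-methyl-3-[(1R,4R,4aS,8aS)-4-methyl-7-methylidene-8-oxo-3-(triisopropylsilyloxy)-1,4,4a,5,6,7,8,8a-octahydronaphthalen-1-yl]-2-(triisopropylsilyloxy)butanamide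
Product: 14 (2R,3S)-N-methoxy-N-methyl-3-[(1R,4R,4aS)-4-methyl-7-methylidene-8-(trifluoromethanesulfonyloxy)-3-(triisopropylsilyloxy)-1,4,4a,5,6,7-hexahydronaphthalen-1-yl]-2-(triisopropylsilyloxy)butanamide
Conditions: KN(SiMe3)2 (1.1 equiv), THF, −78 °C; PhN(SO2CF3)2, −78 to 0 °C
Reagents that add atoms: N-phenylbis(trifluoromethanesulfonimide), O=S(=O)(N(c1ccccc1)S(=O)(=O)C(F)(F)F)C(F)(F)F
Why: With C7 now sp2 the only α-hydrogen is at C8a, so enolisation with the hindered amide base and O-sulfonylation of the cross-conjugated dienolate (enol triflate formation) should give the 8-triflyloxy-7-methylidene diene and erase the C8a stereocentre.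

Step 8
Reactants: 14 (2R,3S)-N-methoxy-N-methyl-3-[(1R,4R,4aS)-4-methyl-7-methylidene-8-(trifluoromethanesulfonyloxy)-3-(triisopropylsilyloxy)-1,4,4a,5,6,7-hexahydronaphthalen-1-yl]-2-(triisopropylsilyloxy)butanamide
Product: 15 (2R,3S)-N-methoxy-N-methyl-3-[(1R,4R,4aS)-4-methyl-7-methylidene-3-(triisopropylsilyloxy)-1,4,4a,5,6,7-hexahydronaphthalen-1-yl]-2-(triisopropylsilyloxy)butanamide
Conditions: Pd(OAc)2 (5 mol%), PPh3 (10 mol%), HCO2H, n-Bu3N, DMF, 60 °C
Reagents that add atoms: none
Why: Palladium-catalysed formate reduction of an enol triflate (oxidative addition to zerovalent palladium, formate exchange, decarboxylation, reductive elimination) should replace OTf by H under buffered conditions that spare both silyl groups and complete the ring A diene.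

Step 9
Reactants: 15 (2R,3S)-N-methoxy-N-methyl-3-[(1R,4R,4aS)-4-methyl-7-methylidene-3-(triisopropylsilyloxy)-1,4,4a,5,6,7-hexahydronaphthalen-1-yl]-2-(triisopropylsilyloxy)butanamide
Product: 17 (2R,3S)-2-hydroxy-N-methoxy-N-methyl-3-[(1S,4S,4aS)-4-methyl-7-methylidene-3-oxo-1,2,3,4,4a,5,6,7-octahydronaphthalen-1-yl]butanamide, via C4-epimeric ketone 16 (not isolated)
Conditions: Bu4NF (3 equiv), THF, 0 °C to rt; then K2CO3, MeOH, rt
Reagents that add atoms: none
Why: Fluoride cleaves the silyl enol ether and the silyl ether, and the released ketone 16, whose C4 methyl is axial (cis to C5), should equilibrate by base-mediated enolisation to the equatorial C4 epimer 17, trans to the C4a–C5 bond; C1 and C4a are not enolisable and the unconjugated ring A diene is inert to base.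

Step 10
Reactants: 17 (2R,3S)-2-hydroxy-N-methoxy-N-methyl-3-[(1S,4S,4aS)-4-methyl-7-methylidene-3-oxo-1,2,3,4,4a,5,6,7-octahydronaphthalen-1-yl]butanamide
Product: 18 (2R,3S)-2-hydroxy-3-[(1S,3R,4S,4aS)-3-hydroxy-4-methyl-7-methylidene-1,2,3,4,4a,5,6,7-octahydronaphthalen-1-yl]-N-methoxy-N-methylbutanamide
Conditions: LiBH(s-Bu)3 (2.5 equiv), THF, −78 °C; aqueous NH4Cl
Reagents that add atoms: none
Why: The bulky trialkylborohydride should attack the ring B cyclohexanone from the equatorial direction, away from the axial hydrogens at C1 and C4a, giving the axial C3 alcohol cis to the equatorial C4 methyl (3R), while the amide, deactivated as its α-alkoxide, is not reduced at −78 °C.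

Step 11
Reactants: 18 (2R,3S)-2-hydroxy-3-[(1S,3R,4S,4aS)-3-hydroxy-4-methyl-7-methylidene-1,2,3,4,4a,5,6,7-octahydronaphthalen-1-yl]-N-methoxy-N-methylbutanamide
Product: 19 (5R,6S)-5-hydroxy-6-[(1S,3R,4S,4aS)-3-hydroxy-4-methyl-7-methylidene-1,2,3,4,4a,5,6,7-octahydronaphthalen-1-yl]-2-methylhept-2-en-4-one
Conditions: Me2C=CHMgBr (4 equiv), THF, 0 °C to rt; aqueous NH4Cl
Reagents that add atoms: (2-methylprop-1-en-1-yl)magnesium bromide, CC(C)=C[Mg]Br
Why: Grignard addition to the Weinreb amide stops at the chelated tetrahedral intermediate, which collapses to the enone only on work-up, so neither over-addition nor epimerisation of the α-carbinol centre is expected; the two hydroxyls are carried as magnesium alkoxides.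

Step 12
Reactants: 19 (5R,6S)-5-hydroxy-6-[(1S,3R,4S,4aS)-3-hydroxy-4-methyl-7-methylidene-1,2,3,4,4a,5,6,7-octahydronaphthalen-1-yl]-2-methylhept-2-en-4-one
Product: 20 (5R,6S)-6-[(1S,3R,4S,4aS)-3-acetoxy-4-methyl-7-methylidene-1,2,3,4,4a,5,6,7-octahydronaphthalen-1-yl]-2-methyl-4-oxohept-2-en-5-yl acetate (target)
Conditions: Ac2O, DMAP (cat.), pyridine, CH2Cl2, 0 °C to rt
Reagents that add atoms: acetic anhydride, CC(=O)OC(C)=O
Why: DMAP-catalysed acylation should esterify both secondary hydroxyls (the axial ring B C3–OH and the α-ketol OH) under mildly basic conditions that spare the acid-sensitive exocyclic diene and the α-stereocentre of the ketone.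

Compound list
1 | ethyl glyoxylate (ethyl 2-oxoacetate) | CCOC(=O)C=O | starting material
2 | (Z)-crotylboronic acid pinacol ester | C/C=C\CB1OC(C)(C)C(C)(C)O1 | starting material
3 | ethyl (2R,3S)-3-methyl-2-[(4,4,5,5-tetramethyl-1,3,2-dioxaborolan-2-yl)oxy]pent-4-enoate | C=C[C@H](C)[C@@H](OB1OC(C)(C)C(C)(C)O1)C(=O)OCC | intermediate (not isolated)
4 | ethyl (2R,3S)-2-hydroxy-3-methylpent-4-enoate | C=C[C@H](C)[C@@H](O)C(=O)OCC | intermediate
5 | (2R,3S)-2-hydroxy-N-methoxy-N,3-dimethylpent-4-enamide | C=C[C@H](C)[C@@H](O)C(=O)N(C)OC | intermediate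
6 | pent-1-en-3-one | CCC(=O)C=C | starting material
7 | (2R,3S,4E)-2-hydroxy-N-methoxy-N,3-dimethyl-6-oxooct-4-enamide | CCC(=O)/C=C/[C@H](C)[C@@H](O)C(=O)N(C)OC | intermediate
8 | (2R,3S,4E,6Z)-N-methoxy-N,3-dimethyl-2,6-bis(triisopropylsilyloxy)octa-4,6-dienamide | C/C=C(O[Si](C(C)C)(C(C)C)C(C)C)/C=C/[C@H](C)[C@@H](O[Si](C(C)C)(C(C)C)C(C)C)C(=O)N(C)OC | intermediate
9 | cyclohex-2-en-1-one | O=C1C=CCCC1 | starting material
10 | (2R,3S)-N-methoxy-N-methyl-3-[(1R,4R,4aS,8aS)-4-methyl-8-oxo-3-(triisopropylsilyloxy)-1,4,4a,5,6,7,8,8a-octahydronaphthalen-1-yl]-2-(triisopropylsilyloxy)butanamide (cis-fused; H at C1, C4, C4a and C8a all cis) | O=C1CCC[C@H]2[C@@H](C)C(O[Si](C(C)C)(C(C)C)C(C)C)=C[C@@H]([C@H](C)[C@@H](O[Si](C(C)C)(C(C)C)C(C)C)C(=O)N(C)OC)[C@@H]12 | intermediate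
11 | 7-[(dimethylamino)methyl] derivative of 10 (Mannich base; C7 epimers) | O=C1C(CN(C)C)CC[C@H]2[C@@H](C)C(O[Si](C(C)C)(C(C)C)C(C)C)=C[C@@H]([C@H](C)[C@@H](O[Si](C(C)C)(C(C)C)C(C)C)C(=O)N(C)OC)[C@@H]12 | intermediate (not isolated)
12 | 7-[(trimethylammonio)methyl] derivative of 10, iodide (C7 epimers) | O=C1C(C[N+](C)(C)C)CC[C@H]2[C@@H](C)C(O[Si](C(C)C)(C(C)C)C(C)C)=C[C@@H]([C@H](C)[C@@H](O[Si](C(C)C)(C(C)C)C(C)C)C(=O)N(C)OC)[C@@H]12.[I-] | intermediate (not isolated)
13 | (2R,3S)-N-methoxy-N-methyl-3-[(1R,4R,4aS,8aS)-4-methyl-7-methylidene-8-oxo-3-(triisopropylsilyloxy)-1,4,4a,5,6,7,8,8a-octahydronaphthalen-1-yl]-2-(triisopropylsilyloxy)butanamide | O=C1C(=C)CC[C@H]2[C@@H](C)C(O[Si](C(C)C)(C(C)C)C(C)C)=C[C@@H]([C@H](C)[C@@H](O[Si](C(C)C)(C(C)C)C(C)C)C(=O)N(C)OC)[C@@H]12 | intermediate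
14 | (2R,3S)-N-methoxy-N-methyl-3-[(1R,4R,4aS)-4-methyl-7-methylidene-8-(trifluoromethanesulfonyloxy)-3-(triisopropylsilyloxy)-1,4,4a,5,6,7-hexahydronaphthalen-1-yl]-2-(triisopropylsilyloxy)butanamide | C=C1C(OS(=O)(=O)C(F)(F)F)=C2[C@@H](CC1)[C@@H](C)C(O[Si](C(C)C)(C(C)C)C(C)C)=C[C@H]2[C@H](C)[C@@H](O[Si](C(C)C)(C(C)C)C(C)C)C(=O)N(C)OC | intermediate
15 | (2R,3S)-N-methoxy-N-methyl-3-[(1R,4R,4aS)-4-methyl-7-methylidene-3-(triisopropylsilyloxy)-1,4,4a,5,6,7-hexahydronaphthalen-1-yl]-2-(triisopropylsilyloxy)butanamide | C=C1C=C2[C@@H](CC1)[C@@H](C)C(O[Si](C(C)C)(C(C)C)C(C)C)=C[C@H]2[C@H](C)[C@@H](O[Si](C(C)C)(C(C)C)C(C)C)C(=O)N(C)OC | intermediate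
16 | (2R,3S)-2-hydroxy-N-methoxy-N-methyl-3-[(1S,4R,4aS)-4-methyl-7-methylidene-3-oxo-1,2,3,4,4a,5,6,7-octahydronaphthalen-1-yl]butanamide | C=C1C=C2[C@@H](CC1)[C@@H](C)C(=O)C[C@H]2[C@H](C)[C@@H](O)C(=O)N(C)OC | intermediate (not isolated)
17 | (2R,3S)-2-hydroxy-N-methoxy-N-methyl-3-[(1S,4S,4aS)-4-methyl-7-methylidene-3-oxo-1,2,3,4,4a,5,6,7-octahydronaphthalen-1-yl]butanamide | C=C1C=C2[C@@H](CC1)[C@H](C)C(=O)C[C@H]2[C@H](C)[C@@H](O)C(=O)N(C)OC | intermediate
18 | (2R,3S)-2-hydroxy-3-[(1S,3R,4S,4aS)-3-hydroxy-4-methyl-7-methylidene-1,2,3,4,4a,5,6,7-octahydronaphthalen-1-yl]-N-methoxy-N-methylbutanamide | C=C1C=C2[C@@H](CC1)[C@H](C)[C@H](O)C[C@H]2[C@H](C)[C@@H](O)C(=O)N(C)OC | intermediate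
19 | (5R,6S)-5-hydroxy-6-[(1S,3R,4S,4aS)-3-hydroxy-4-methyl-7-methylidene-1,2,3,4,4a,5,6,7-octahydronaphthalen-1-yl]-2-methylhept-2-en-4-one | C=C1C=C2[C@@H](CC1)[C@H](C)[C@H](O)C[C@H]2[C@H](C)[C@@H](O)C(=O)C=C(C)C | intermediate
20 | (5R,6S)-6-[(1S,3R,4S,4aS)-3-acetoxy-4-methyl-7-methylidene-1,2,3,4,4a,5,6,7-octahydronaphthalen-1-yl]-2-methyl-4-oxohept-2-en-5-yl acetate (CNP0302999.1) | C=C1C=C2[C@@H](CC1)[C@H](C)[C@H](OC(C)=O)C[C@H]2[C@H](C)[C@@H](OC(C)=O)C(=O)C=C(C)C | target

Total step count: 12 steps.
Longest linear sequence: 12 steps (from ethyl glyoxylate 1).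

Steps most likely to fail

Step 5. The cationic boron catalyst may turn over poorly because the amide and silyl ethers of 8 compete for it, and diene π-facial selectivity may erode if the catalyst and the allylic stereocentre of 8 are mismatched. The fallback sets out from 8 and comes back at 10, and it moves the facial control onto the dienophile as a covalent auxiliary. Diene 8 is combined under chelating ZnBr2 in CH2Cl2 at −20 °C with (S)-2-(4-methylbenzenesulfinyl)cyclohex-2-en-1-one F1, a known, doubly activated dienophile prepared beforehand by the standard sulfinate route. In the zinc chelate of the sulfinyl and carbonyl oxygens the aryl group blocks one enone face, so the same endo [4+2] cycloaddition should give the C8a-sulfinyl adduct F2 (other stereocentres as in 10, sulfur on the face of the former C8a hydrogen). Reductive C–S cleavage with aluminium amalgam in wet THF at 0 °C should then return 10; any trans-fused C8a epimer formed alongside converges with 10 at triflate 14.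

Step 7. The amide base may add in conjugate fashion to the exo-methylene ketone, or removal of the hindered C8a hydrogen may be slow enough for 13 to dimerise. The fallback sets out from 13 and comes back at 15, and it removes the C8 oxygen as an allylic leaving group instead of as an enol triflate. Carbonyl-selective reduction (NaBH4, CeCl3, MeOH, −78 °C) should give the C8 allylic alcohol F3 (either C8 epimer serves). Methyl chloroformate and pyridine convert it into the allylic methyl carbonate F4. Pd(PPh3)4 in dioxane at 80 °C should ionise F4 to the π-allyl complex, whose only β-hydrogen (C8a–H) is lost to give diene 15.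

Step 9. The thermodynamic equilibration at C4 may be incomplete or only weakly biased, because only one syn-axial hydrogen opposes the axial methyl in this ring. The fallback sets out from 15, through the 16/17 mixture that step 9 gives, and comes back at 17; it replaces thermodynamic by kinetic control. The mixture is converted under equilibrating conditions (Me3SiCl, NaI, Et3N, MeCN) into the tetrasubstituted C3–C4 bis(trimethylsilyl) enol ether F5, which is also O-silylated on the side-chain hydroxyl. Bu4NF buffered with AcOH at −78 °C then releases the enolate, which should be protonated axially at C4, anti to the axial C4a hydrogen, so that the methyl ends equatorial; the side-chain hydroxyl is freed in the same operation, giving 17.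

Further compounds
F1 | step 5 | (S)-2-(4-methylbenzenesulfinyl)cyclohex-2-en-1-one | O=C1CCCC=C1[S@@](=O)c1ccc(C)cc1
F2 | step 5 | 8a-[(S)-4-methylbenzenesulfinyl] analogue of 10 (sulfinyl group in place of the C8a hydrogen, all other stereocentres as in 10) | O=C1CCC[C@H]2[C@@H](C)C(O[Si](C(C)C)(C(C)C)C(C)C)=C[C@@H]([C@H](C)[C@@H](O[Si](C(C)C)(C(C)C)C(C)C)C(=O)N(C)OC)[C@@]12[S@@](=O)c1ccc(C)cc1
F3 | step 7 | C8 allylic alcohol from 13 (8-hydroxy-7-methylidene; C8 epimers, other stereocentres as in 13) | OC1C(=C)CC[C@H]2[C@@H](C)C(O[Si](C(C)C)(C(C)C)C(C)C)=C[C@@H]([C@H](C)[C@@H](O[Si](C(C)C)(C(C)C)C(C)C)C(=O)N(C)OC)[C@@H]12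
F4 | step 7 | C8 methyl carbonate of F3 | COC(=O)OC1C(=C)CC[C@H]2[C@@H](C)C(O[Si](C(C)C)(C(C)C)C(C)C)=C[C@@H]([C@H](C)[C@@H](O[Si](C(C)C)(C(C)C)C(C)C)C(=O)N(C)OC)[C@@H]12
F5 | step 9 | C3–C4 trimethylsilyl enol ether of 17 with the side-chain hydroxyl as its trimethylsilyl ether (C1, C4a and side-chain stereocentres as in 17) | C=C1C=C2[C@@H](CC1)C(C)=C(O[Si](C)(C)C)C[C@H]2[C@H](C)[C@@H](O[Si](C)(C)C)C(=O)N(C)OC
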